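(The numbers of this flask come from no measurement; the run is a simulation.)

Early in the flask, each turn of electrophile with nucleophile makes target and sets one acid free, so the questions below come down to counting such turns.

| setting | north | west | south |
|---|---|---|---|
| electrophile | 0.23 M | 0.23 M | 0.23 M |
| nucleophile | 0.253 M | 0.253 M | 0.253 M |
| free base | 0.230 M | 0.460 M | 0.920 M |
| time | 2.5 d | 2.5 d | 2.5 d |

    nucleophile + target → over-reaction product (k1 = 5.9 × 10⁻⁵ /M/s)
    acid set free + free base ⇌ salt of the base, settled at all times (K2 = 10 /M)
    nucleophile + acid set free ⇌ protonated nucleophile, settled at all times (K3 = 11000 /M)
    electrophile + nucleophile → acid set free + target (k4 = 8.5 × 10⁻⁵ /M/s)
    2 free base → homo dimer (k5 = 5.9 × 10⁻⁵ /M/s)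

- where a step has two of a species, its rate is k times that concentration squared, and two are used at each turn
- run time (north): 2.5 d

1. part of the electrophile that has reacted at the end, north
2. part of the electrophile that has reacted at the end, west
3. part of the electrophile that has reacted at the end, south
4. what raising the concentration of free base from its lowest to its highest value here does to the part of the electrophile that has reacted (changes below 5 percentage points count as none) (it falls / no change / it rises)

At the start, the takers of the acid weigh in as equilibrium constant times concentration. In north, nucleophile counts 2780 and free base 2.3. In south, with free base at 0.920 M instead of 0.230 M, free base still counts 9.20 against the same 2780 for nucleophile. So in both flasks, as long as that order stands, the acid goes to nucleophile and each turn costs two nucleophile, one reacted and one protonated; north and south should end level, and west, whose free base lies between them, with them.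

Counting turnovers at two nucleophile per turn gives the turnover share, the nucleophile charged divided by two and taken over the electrophile charged: 55.0%. A charge of 1.10 equivalents therefore makes nucleophile the limiting reagent. With the other concentrations as charged, the half-life of electrophile by the main step alone in north is 0.37 d, shorter than the run of 2.5 d, but that comparison holds for the start.

The over-reaction takes nucleophile as well, and its selectivity factor, over-reaction constant over main constant, is 0.694. If north has turned half of its electrophile, that factor puts over-reaction product at 11.4% of the electrophile charged. The nucleophile needed is then 0.256 M, a little more than the 0.253 M charged. The reckoning therefore stops north just under half.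

The forecast gives 50% for north, 50.7% for west and 51.2% for south, trend no change, since “each turn of the main reaction also removes a nucleophile”, and its south stands a little above its north where this reckoning has them level.

North reacted 50.0%, less than the turnover share of 55.0%, with free nucleophile at 0.922% of its charge at the end, and from north to south the answer moved 0.024 percentage points, which counts as no change. West's answer has moved by 5 points at nucleophile charges of 0.224 M and 0.284 M. A neighbour of north charged with 0.10 M of nucleophile has a turnover share of 21.7%; it reacted 21.8%, with over-reaction product at 1.84% of the electrophile charged.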